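Ring A (cyclohexene C1(OAc)–C2–C3=C4(Me)–C5(H)–C17(Me)) hides a Diels–Alder retron once its alkene is shifted to C2=C3: C1 and C4 are the termini of a 1-silyloxy-1,3-pentadiene, and the trans ring-fusion pair C17/C5 is an (E)-2-methyl-2-enal. One catalytic enantioselective cycloaddition of diene 5 and chloro-enal 3 forms C1–C17 and C4–C5, builds quaternary C17 next to C5 (trans) and sets the absolute configuration. C16 is set by a catalytic alkylzinc addition and relays to C1 (Evans–Tishchenko), C13 is bought, and ten-membered ring B is closed last by a butenolide vinylogous aldol–elimination.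

Key step: step 3

Remarks.
- Atom labels: ring A = C1, C2, C3, C4, C5, C17; ring B = C5, C6, C7, C11, C12, C13, C14, C15, C16, C17; butenolide = C7, C8, C9, O10, C11.
- Assumption: in step 3 the oxazaborolidinium catalyst shields the enal face as in the formyl C–H···O binding model for α-substituted enals. If the opposite sense is found, the enantiomeric catalyst is used with no other change.

Step 1
Reactants: 1 chloroacetaldehyde; 2 2-(triphenylphosphoranylidene)propanal
Product: 3 (E)-4-chloro-2-methylbut-2-enal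
Conditions: 1 (50% aq.), CH2Cl2, rt
Reagents that add atoms: none
Why: Wittig olefination with the formyl-stabilised ylide is E-selective and should give the trisubstituted enal whose geometry later fixes the trans C17/C5 relationship.

Step 2
Reactants: 4 (E)-pent-2-enal
Product: 5 triethyl[(1E,3E)-penta-1,3-dien-1-yloxy]silane
Conditions: Et3SiOTf, Et3N, Et2O, 0 °C to rt
Reagents that add atoms: triethylsilyl trifluoromethanesulfonate, CC[Si](CC)(CC)OS(=O)(=O)C(F)(F)F
Why: Soft enolisation (O-silylation, then γ-deprotonation by the amine) should give the 1-silyloxydiene, mainly 1E, of which the 1E,3E isomer is the one that reacts in step 3.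

Step 3
Reactants: 3 (E)-4-chloro-2-methylbut-2-enal; 5 triethyl[(1E,3E)-penta-1,3-dien-1-yloxy]silane
Product: 6 ring-A aldehyde (1R,2S,5R,6S)-6-(chloromethyl)-1,5-dimethyl-2-(triethylsilyloxy)cyclohex-3-ene-1-carbaldehyde
Conditions: (R)-B-(o-tolyl)oxazaborolidine derived from (R)-α,α-diphenylprolinol (20 mol%), HNTf2 (16 mol%), 5 (3 equiv), CH2Cl2, −78 to −40 °C
Reagents that add atoms: none
Why: Concerted, asynchronous [4+2] cycloaddition of the s-cis diene to the enal held s-trans on the cationic oxazaborolidine (boron on the carbonyl oxygen, formyl C–H···O contact), the closest known reaction type being the oxazaborolidinium-catalysed Diels–Alder reaction of 2-methylacrolein-type enals with 1-oxygenated dienes. Ring A closes by intermolecular suprafacial/suprafacial [4+2] addition, C4 bonding in advance to the enal β-carbon C5 and C1 to the α-carbon C17. C17 and C5 are set trans (CHO versus CH2Cl) by the E geometry of 3 and in the absolute sense by the catalyst, which leaves one enal face open; C1 (OSiEt3 cis to CHO) follows from the endo transition state and C4 (Me cis to OSiEt3) from the E,E geometry of 5. The step needs "ortho" regioselectivity (oxygenated terminus to C17), which the silyloxy group secures by making C4 the nucleophilic terminus and outweighing the C4 methyl. It also needs enantioface selectivity, which rests on the catalyst; endo/exo and C4 are not critical, because C1 is later oxidised and C4 becomes sp2. Only the 1E,3E isomer of 5 can reach the s-cis conformation, so minor diene isomers should be left behind.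

Step 4
Reactants: 7 (R)-(2-methyloxiran-2-yl)methanol
Product: 8 (S)-2-methylbut-3-ene-1,2-diol
Conditions: Me3S+ I− (3.5 equiv), n-BuLi (3.5 equiv), THF, −10 °C to rt
Reagents that add atoms: trimethylsulfonium iodide, C[S+](C)C.[I-]
Why: Corey–Chaykovsky-type opening at the epoxide CH2 by dimethylsulfonium methylide and ylide-mediated loss of Me2S (one-carbon homologation to the allylic alcohol) should leave the quaternary stereocentre untouched, the Payne rearrangement of this glycidol being degenerate.

Step 5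
Reactants: 8 (S)-2-methylbut-3-ene-1,2-diol
Product: 9 (S)-4-ethenyl-2,2,4-trimethyl-1,3-dioxolane
Conditions: 2,2-dimethoxypropane, PPTS (cat.), CH2Cl2, rt
Reagents that add atoms: 2,2-dimethoxypropane, COC(C)(C)OC
Why: Acid-catalysed transacetalisation should close the five-membered acetonide of the primary/tertiary 1,2-diol.

Step 6
Reactants: 9 (S)-4-ethenyl-2,2,4-trimethyl-1,3-dioxolane; 6 ring-A aldehyde
Product: 12 C16 (S)-alcohol, via alkyldiethylborane 10 (not isolated), via dialkylzinc 11 (not isolated)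
Conditions: 9, Et2BH (from Et3B and BH3·SMe2), 0 °C to rt; Et2Zn, 0 °C, volatiles removed; then 6, Ti(OiPr)4, (1R,2R)-1,2-bis(trifluoromethanesulfonamido)cyclohexane (10 mol%), toluene, −20 to 0 °C; aq. NH4Cl
Reagents that add atoms: none
Why: Anti-Markovnikov hydroboration, boron–zinc exchange and titanium-bis(sulfonamide)-catalysed asymmetric 1,2-addition of the dialkylzinc should form C15–C16, the chiral titanium complex directing C15 to the Si face of the formyl group so that C16 is S.

Step 7
Reactants: 12 C16 (S)-alcohol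
Product: 13 C1,C16-diol
Conditions: HF·pyridine, pyridine, THF, 0 °C
Reagents that add atoms: none
Why: Buffered fluoride should cleave the secondary triethylsilyl ether while acetonide and alkyl chloride stay intact.

Step 8
Reactants: 13 C1,C16-diol
Product: 14 hydroxy enone
Conditions: MnO2, CH2Cl2, rt
Reagents that add atoms: none
Why: MnO2 oxidises only the allylic C1 alcohol, not the saturated C16 carbinol, and should give the enone needed to move the ring alkene.

Step 9
Reactants: 14 hydroxy enone
Product: 16 β,γ-unsaturated hydroxy ketone, via bis-silyl dienol ether 15 (not isolated)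
Conditions: Me3SiOTf, Et3N, CH2Cl2, 0 °C; then Bu4NF, AcOH, THF, −78 °C
Reagents that add atoms: none
Why: With C17 quaternary only γ-deprotonation at C4 is possible, so silylation should give the 2-silyloxy-1,3-diene (the C16 silyl ether blocking retro-aldol cleavage), and fluoride-induced kinetic α-protonation at C2 (deconjugation) should deliver the C3=C4 alkene.

Step 10
Reactants: 16 β,γ-unsaturated hydroxy ketone
Product: 17 C16 isovalerate C1 alcohol
Conditions: SmI2 (30 mol%), 3-methylbutanal (5 equiv), THF, −10 °C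
Reagents that add atoms: 3-methylbutanal, CC(C)CC=O
Why: Evans–Tishchenko reduction, in which the samarium-bound hemiacetal of the C16 alcohol delivers hydride to the C1 ketone through a chair transition state (C15 equatorial), should give the 1,3-anti diol monoester, that is C1 S with the isovalerate on O16.

Step 11
Reactants: 17 C16 isovalerate C1 alcohol
Product: 18 diester chloride
Conditions: Ac2O, pyridine, DMAP (cat.), CH2Cl2, 0 °C to rt
Reagents that add atoms: acetic anhydride, CC(=O)OC(C)=O
Why: DMAP-catalysed acetylation of the hindered secondary alcohol should proceed without acyl migration if run promptly after step 10.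

Step 12
Reactants: 18 diester chloride
Product: 19 diester iodide
Conditions: NaI, 2-butanone, 80 °C
Reagents that add atoms: sodium iodide, [Na+].[I-]
Why: Finkelstein exchange (SN2 at the primary C6) should give the iodide needed for zinc insertion.

Step 13
Reactants: 20 3-methyltetronic acid
Product: 21 4-methyl-5-oxo-2,5-dihydrofuran-3-yl trifluoromethanesulfonate
Conditions: Tf2O, iPr2NEt, CH2Cl2, −78 °C
Reagents that add atoms: trifluoromethanesulfonic anhydride, O=S(=O)(OS(=O)(=O)C(F)(F)F)C(F)(F)F
Why: O-Sulfonylation of the vinylogous acid should give the enol triflate, a standard cross-coupling electrophile.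

Step 14
Reactants: 19 diester iodide; 21 butenolide triflate
Product: 23 C6–C7 coupled butenolide, via alkylzinc iodide 22 (not isolated)
Conditions: Zn dust, LiCl, THF, 40 °C; then 21, Pd(OAc)2 (5 mol%), SPhos (10 mol%), THF, rt
Reagents that add atoms: none
Why: Zinc insertion into the primary C–I bond and Negishi sp3–sp2 coupling with the β-triflyloxy butenolide should form C6–C7 while esters, acetonide and alkene are tolerated.

Step 15
Reactants: 23 C6–C7 coupled butenolide
Product: 24 C12,C13-diol
Conditions: AcOH/H2O/THF (3:1:1), 40 °C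
Reagents that add atoms: none
Why: Mild acid hydrolysis should remove the acetonide while esters and butenolide survive.

Step 16
Reactants: 24 C12,C13-diol
Product: 25 α-hydroxy aldehyde
Conditions: SO3·pyridine, DMSO, iPr2NEt, CH2Cl2, 0 °C
Reagents that add atoms: none
Why: Parikh–Doering oxidation should convert the primary alcohol to the aldehyde, the tertiary alcohol being inert and glycol cleavage avoided.

Step 17
Reactants: 25 α-hydroxy aldehyde
Product: 29 CNP0208239.1, via silyloxyfuran aldehyde 26 (not isolated), via macrocyclic aldol bis-silyl ether 27 (not isolated), via target 13-O-trimethylsilyl ether 28 (not isolated)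
Conditions: Me3SiOTf, iPr2NEt, CH2Cl2 (1 mM), −78 to 0 °C; then DBU, rt; aq. citric acid/THF work-up
Reagents that add atoms: none
Why: One-pot vinylogous Mukaiyama aldol/elimination, in which silylation protects the tertiary alcohol and turns the butenolide into a 2-silyloxyfuran whose γ-carbon C11 adds to the silyl-activated aldehyde C12 (ten-membered ring closure), after which DBU should effect E1cB loss of silanolate to the ylidene, the ring allowing only the in-ring cis alkene (E-ylidene), while C13 is untouched.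

Compound list
1 | chloroacetaldehyde | ClCC=O | starting material
2 | 2-(triphenylphosphoranylidene)propanal | CC(C=O)=P(c1ccccc1)(c1ccccc1)c1ccccc1 | starting material
3 | (E)-4-chloro-2-methylbut-2-enal | O=C/C(C)=C/CCl | intermediate
4 | (E)-pent-2-enal | CC/C=C/C=O | starting material
5 | triethyl[(1E,3E)-penta-1,3-dien-1-yloxy]silane | C/C=C/C=C/O[Si](CC)(CC)CC | intermediate
6 | (1R,2S,5R,6S)-6-(chloromethyl)-1,5-dimethyl-2-(triethylsilyloxy)cyclohex-3-ene-1-carbaldehyde (CHO cis to OSiEt3, trans to CH2Cl) | CC[Si](CC)(CC)O[C@H]1C=C[C@@H](C)[C@H](CCl)[C@@]1(C)C=O | intermediate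
7 | (R)-(2-methyloxiran-2-yl)methanol ((R)-2-methylglycidol) | OC[C@@]1(C)OC1 | starting material
8 | (S)-2-methylbut-3-ene-1,2-diol | OC[C@@](C)(O)C=C | intermediate
9 | (S)-4-ethenyl-2,2,4-trimethyl-1,3-dioxolane | CC1(C)OC[C@@](C)(O1)C=C | intermediate
10 | diethyl{2-[(4S)-2,2,4-trimethyl-1,3-dioxolan-4-yl]ethyl}borane (not isolated) | CCB(CC)CC[C@@]1(C)COC(C)(C)O1 | intermediate
11 | bis{2-[(4S)-2,2,4-trimethyl-1,3-dioxolan-4-yl]ethyl}zinc (not isolated) | [Zn](CC[C@@]1(C)COC(C)(C)O1)CC[C@@]1(C)COC(C)(C)O1 | intermediate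
12 | C16 (S)-alcohol: 6 with CHO replaced by (S)-CH(OH)CH2CH2-[(4S)-2,2,4-trimethyl-1,3-dioxolan-4-yl] | CC[Si](CC)(CC)O[C@H]1C=C[C@@H](C)[C@H](CCl)[C@@]1(C)[C@@H](O)CC[C@@]3(C)COC(C)(C)O3 | intermediate
13 | C1,C16-diol: 12 with the C1 silyl ether cleaved (1,3-anti diol) | O[C@H]1C=C[C@@H](C)[C@H](CCl)[C@@]1(C)[C@@H](O)CC[C@@]3(C)COC(C)(C)O3 | intermediate
14 | hydroxy enone: cyclohex-2-enone (C1=O, C2=C3) with C4 Me, C5 CH2Cl, C17 Me and the (16S)-hydroxy side chain | O=C1C=C[C@@H](C)[C@H](CCl)[C@@]1(C)[C@@H](O)CC[C@@]3(C)COC(C)(C)O3 | intermediate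
15 | bis(trimethylsilyl) dienol ether of 14 (C1 OSiMe3, C1=C2, C3=C4; C16 OSiMe3) (not isolated) | C[Si](C)(C)OC1=CC=C(C)[C@H](CCl)[C@@]1(C)[C@@H](O[Si](C)(C)C)CC[C@@]3(C)COC(C)(C)O3 | intermediate
16 | β,γ-unsaturated hydroxy ketone (C1=O, C3=C4) with (16S)-OH | O=C1CC=C(C)[C@H](CCl)[C@@]1(C)[C@@H](O)CC[C@@]3(C)COC(C)(C)O3 | intermediate
17 | (1S,16S) C1 alcohol, C16 3-methylbutanoate (1,3-anti) | O[C@H]1CC=C(C)[C@H](CCl)[C@@]1(C)[C@@H](OC(=O)CC(C)C)CC[C@@]3(C)COC(C)(C)O3 | intermediate
18 | C1 acetate, C16 3-methylbutanoate, C6 chloride | CC(=O)O[C@H]1CC=C(C)[C@H](CCl)[C@@]1(C)[C@@H](OC(=O)CC(C)C)CC[C@@]3(C)COC(C)(C)O3 | intermediate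
19 | C1 acetate, C16 3-methylbutanoate, C6 iodide | CC(=O)O[C@H]1CC=C(C)[C@H](CI)[C@@]1(C)[C@@H](OC(=O)CC(C)C)CC[C@@]3(C)COC(C)(C)O3 | intermediate
20 | 3-methyltetronic acid (4-hydroxy-3-methylfuran-2(5H)-one) | CC1=C(O)COC1=O | starting material
21 | 4-methyl-5-oxo-2,5-dihydrofuran-3-yl trifluoromethanesulfonate | CC1=C(OS(=O)(=O)C(F)(F)F)COC1=O | intermediate
22 | C6 alkylzinc iodide of 19 (not isolated) | CC(=O)O[C@H]1CC=C(C)[C@H](C[Zn]I)[C@@]1(C)[C@@H](OC(=O)CC(C)C)CC[C@@]3(C)COC(C)(C)O3 | intermediate
23 | C6–C7 coupled butenolide with C12,C13 acetonide | CC(=O)O[C@H]1CC=C(C)[C@H](CC2=C(C)C(=O)OC2)[C@@]1(C)[C@@H](OC(=O)CC(C)C)CC[C@@]3(C)COC(C)(C)O3 | intermediate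
24 | (13S) C12,C13-diol | CC(=O)O[C@H]1CC=C(C)[C@H](CC2=C(C)C(=O)OC2)[C@@]1(C)[C@@H](OC(=O)CC(C)C)CC[C@](C)(O)CO | intermediate
25 | (13S) α-hydroxy aldehyde (C12 CHO) | CC(=O)O[C@H]1CC=C(C)[C@H](CC2=C(C)C(=O)OC2)[C@@]1(C)[C@@H](OC(=O)CC(C)C)CC[C@](C)(O)C=O | intermediate
26 | 2-(trimethylsilyloxy)furan with C13 OSiMe3 and C12 CHO (not isolated) | CC(=O)O[C@H]1CC=C(C)[C@H](Cc2coc(O[Si](C)(C)C)c2C)[C@@]1(C)[C@@H](OC(=O)CC(C)C)CC[C@](C)(O[Si](C)(C)C)C=O | intermediate
27 | macrocyclic aldol adduct, C12 and C13 OSiMe3, C11/C12 epimers (not isolated) | CC(=O)O[C@H]1CC=C(C)[C@@H]2CC3=C(C)C(=O)OC3C(O[Si](C)(C)C)[C@@](C)(O[Si](C)(C)C)CC[C@H](OC(=O)CC(C)C)[C@@]12C | intermediate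
28 | 13-O-trimethylsilyl ether of the target (not isolated) | CC(=O)O[C@H]1CC=C(C)[C@@H]2CC3=C(C)C(=O)O/C3=C/[C@@](C)(O[Si](C)(C)C)CC[C@H](OC(=O)CC(C)C)[C@@]12C | intermediate
29 | CNP0208239.1 | CC(=O)O[C@H]1CC=C(C)[C@@H]2CC3=C(C)C(=O)O/C3=C/[C@@](C)(O)CC[C@H](OC(=O)CC(C)C)[C@@]12C | target

Total step count: 17. Longest linear sequence: 13 steps (steps 1, 3, 6, 7, 8, 9, 10, 11, 12, 14, 15, 16, 17).

Steps most likely to fail

Step 17. Transannular strain may let intermolecular aldol oligomerisation outrun ten-membered ring closure, or the silyloxyfuran may add through its α-carbon. The fallback sets out from 23 and comes back at 29, closing the ring by an intramolecular Horner–Wadsworth–Emmons olefination instead. Compound 23 is converted with iPr3SiOTf/Et3N into the 2-(triisopropylsilyloxy)furan F1, which is brominated at C11 with NBS (THF, −78 °C) to the γ-bromobutenolide F2. Arbuzov reaction with P(OEt)3 (80 °C) should give the γ-phosphonobutenolide F3. Acetonide hydrolysis (AcOH/H2O/THF) gives the phosphonate diol F4, and Parikh–Doering oxidation the phosphonate α-hydroxy aldehyde F5. LiCl/DBU in MeCN at high dilution should then form the C11=C12 bond directly, the ring again dictating the E-ylidene geometry, to give 29.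

Step 6. Addition to the neopentyl-type aldehyde may be slow, and the substrate's own facial bias may oppose the catalyst, eroding selectivity at C16. The fallback sets out from 9 and 6 and comes back at 13, replacing catalyst control by a hydroxyl-directed reduction that uses the endo-derived C1 carbinol. Alkene 9 is hydroborated (9-BBN) and iodinated (I2, NaOMe) to the (S)-iodoethyl dioxolane F6. Lithium–iodine exchange (t-BuLi, −78 °C) and addition to 6 give the C16-epimeric alcohols F7, which Dess–Martin oxidation converts to the C16 ketone F8. HF·pyridine frees the C1 alcohol to give the β-hydroxy ketone F9, and Evans–Saksena reduction (Me4NBH(OAc)3, MeCN/AcOH, −20 °C) should deliver the 1,3-anti diol 13.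

Step 3. The catalyst may discriminate the enal faces insufficiently, or a stepwise Mukaiyama–Michael addition with silyl transfer may compete with ring closure. The fallback sets out from 4 and 3 and comes back at 13, using a covalently bound chiral group on the diene. The potassium dienolate of 4 (KOtBu, THF, −78 °C) is acylated with (R)-O-methylmandeloyl chloride to the (1E,3E)-penta-1,3-dienyl (R)-2-methoxy-2-phenylacetate F10. Its BF3·OEt2-promoted Diels–Alder reaction with 3 should give the C1 mandelate aldehyde F11, one diene face being shielded by the phenyl group; the (S)-ester would be used if the sense proves opposite. Alkylzinc addition as in step 6 gives the C16 alcohol C1 mandelate F12, and methanolysis (K2CO3, MeOH) gives 13.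

Further compounds
F1 | step 17 | 2-(triisopropylsilyloxy)furan derived from 23 | CC(=O)O[C@H]1CC=C(C)[C@H](Cc2coc(O[Si](C(C)C)(C(C)C)C(C)C)c2C)[C@@]1(C)[C@@H](OC(=O)CC(C)C)CC[C@@]3(C)COC(C)(C)O3
F2 | step 17 | γ-bromobutenolide (C11 Br) | CC(=O)O[C@H]1CC=C(C)[C@H](CC2=C(C)C(=O)OC2Br)[C@@]1(C)[C@@H](OC(=O)CC(C)C)CC[C@@]3(C)COC(C)(C)O3
F3 | step 17 | γ-phosphonobutenolide (C11 diethyl phosphonate) | CC(=O)O[C@H]1CC=C(C)[C@H](CC2=C(C)C(=O)OC2P(=O)(OCC)OCC)[C@@]1(C)[C@@H](OC(=O)CC(C)C)CC[C@@]3(C)COC(C)(C)O3
F4 | step 17 | phosphonate C12,C13-diol | CC(=O)O[C@H]1CC=C(C)[C@H](CC2=C(C)C(=O)OC2P(=O)(OCC)OCC)[C@@]1(C)[C@@H](OC(=O)CC(C)C)CC[C@](C)(O)CO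
F5 | step 17 | phosphonate α-hydroxy aldehyde | CC(=O)O[C@H]1CC=C(C)[C@H](CC2=C(C)C(=O)OC2P(=O)(OCC)OCC)[C@@]1(C)[C@@H](OC(=O)CC(C)C)CC[C@](C)(O)C=O
F6 | step 6 | (S)-4-(2-iodoethyl)-2,2,4-trimethyl-1,3-dioxolane | ICC[C@@]1(C)COC(C)(C)O1
F7 | step 6 | C16-epimeric alcohols (12 and its C16 epimer) | CC[Si](CC)(CC)O[C@H]1C=C[C@@H](C)[C@H](CCl)[C@@]1(C)C(O)CC[C@@]3(C)COC(C)(C)O3
F8 | step 6 | C16 ketone, C1 triethylsilyl ether | CC[Si](CC)(CC)O[C@H]1C=C[C@@H](C)[C@H](CCl)[C@@]1(C)C(=O)CC[C@@]3(C)COC(C)(C)O3
F9 | step 6 | C1 hydroxy C16 ketone | O[C@H]1C=C[C@@H](C)[C@H](CCl)[C@@]1(C)C(=O)CC[C@@]3(C)COC(C)(C)O3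
F10 | step 3 | (1E,3E)-penta-1,3-dien-1-yl (R)-2-methoxy-2-phenylacetate | C/C=C/C=C/OC(=O)[C@H](OC)c1ccccc1
F11 | step 3 | ring-A aldehyde with C1 (R)-O-methylmandelate | CO[C@H](c1ccccc1)C(=O)O[C@H]1C=C[C@@H](C)[C@H](CCl)[C@@]1(C)C=O
F12 | step 3 | C16 (S)-alcohol with C1 (R)-O-methylmandelate | CO[C@H](c1ccccc1)C(=O)O[C@H]1C=C[C@@H](C)[C@H](CCl)[C@@]1(C)[C@@H](O)CC[C@@]3(C)COC(C)(C)O3
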